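**Retrosynthetic overview**
1. The strategy rests on oxirane carbon C-2: a quaternary benzylic carbon bonded to the ring oxygen, the ring CH2, the CH2–O–isobutyryl arm and aryl C-1. It is a tertiary C–O stereocentre between two one-carbon arms; with the ring CH2 written as a vinyl group it becomes the aryl-bearing end of an allyl unit.
2. End game: the aryl O–tigloyl bond is made last. The oxirane, the only ring made and kept, is closed in step 11 by the tertiary oxygen on a primary mesylate derived from the vinyl group; the other arm carries the isobutyrate.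
3. Key disconnection: the tertiary C–OH bond of (S)-vinyl diol 16 comes from water and the racemic 4-aryl-4-vinyl-1,3-dioxolan-2-one 14 by palladium-catalysed, enantioconvergent, decarboxylative allylic hydroxylation.
4. Carbonate 14 (a temporary dioxolanone ring, made in step 6 and opened in step 7) comes from diol 11, i.e. vinylMgBr plus α-acetoxy aryl ketone 8, which comes from Friedel–Crafts chloroacetylation of 2,5-dimethoxytoluene. Acetate replaces chloride before the ortho methyl ether is cleaved, so that no o-hydroxyphenacyl chloride (which would close to a benzofuran-3-one) is ever present.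

Key step: step 7

Abbreviations: Ar = 5-methoxy-4-methyl-2-(triisopropylsilyloxy)phenyl. L = (R,R,R)-phosphoramidite, (11bR)-N,N-bis[(R)-1-phenylethyl]dinaphtho[2,1-d:1′,2′-f][1,3,2]dioxaphosphepin-4-amine.

Assumption: the (R,R,R)-antipode of L is taken to give the (S)-diol 16. The sense of induction for an ortho-silyloxyaryl substrate has to be confirmed on the first run; if it is opposite, the (S,S,S)-ligand is used and nothing else changes.

**Step 1**
Reactants: 1 2,5-dimethoxytoluene; 2 chloroacetyl chloride
Product: 3 2-chloro-1-(2,5-dimethoxy-4-methylphenyl)ethan-1-one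
Conditions: AlCl3 (1.2 equiv), CH2Cl2, 0 °C; then ice/aq. HCl
Reagents that add atoms: chloroacetyl chloride, ClCC(=O)Cl
Why: Friedel–Crafts acylation should go to the position para to the methyl group and ortho to a methoxy group, the most activated and least hindered site, and the short cold reaction should leave both methyl ethers intact.

**Step 2**
Reactants: 3 2-chloro-1-(2,5-dimethoxy-4-methylphenyl)ethan-1-one; 4 potassium acetate
Product: 5 2-(2,5-dimethoxy-4-methylphenyl)-2-oxoethyl acetate
Conditions: KOAc (1.5 equiv), NaI (5 mol %), DMF, 25 °C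
Reagents that add atoms: potassium acetate, CC(=O)[O-].[K+]
Why: SN2 displacement at a phenacyl chloride is fast and clean, and it is done while the ortho oxygen is still methylated so that no phenoxide can cyclise onto the CH2Cl carbon.

**Step 3**
Reactants: 5 2-(2,5-dimethoxy-4-methylphenyl)-2-oxoethyl acetate
Product: 6 2-(2-hydroxy-5-methoxy-4-methylphenyl)-2-oxoethyl acetate
Conditions: BCl3 (1.5 equiv), CH2Cl2, −78 → 0 °C; then aq. NaHCO3
Reagents that add atoms: none
Why: Chelation-directed Lewis-acid ether cleavage: BCl3 bound to the ketone oxygen should remove only the ortho methyl group through a six-membered chelate, leaving the other methyl ether and the acetate.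

**Step 4**
Reactants: 6 2-(2-hydroxy-5-methoxy-4-methylphenyl)-2-oxoethyl acetate; 7 triisopropylsilyl trifluoromethanesulfonate
Product: 8 2-Ar-2-oxoethyl acetate
Conditions: TIPSOTf (1.2 equiv), 2,6-lutidine (2 equiv), CH2Cl2, 0 °C
Reagents that add atoms: triisopropylsilyl trifluoromethanesulfonate, CC(C)[Si](C(C)C)(C(C)C)OS(=O)(=O)C(F)(F)F
Why: O-Silylation of the hydrogen-bonded phenol with a silyl triflate is fast, and the weak pyridine base should neither enolise the ketone nor build up phenoxide.

**Step 5**
Reactants: 8 2-Ar-2-oxoethyl acetate; 9 vinylmagnesium bromide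
Product: 11 racemic 2-Ar-but-3-ene-1,2-diol, via racemic hydroxy acetate 10 (not isolated)
Conditions: vinylMgBr (4 equiv), THF, −78 → 0 °C; then aq. NH4Cl
Reagents that add atoms: vinylmagnesium bromide, C=C[Mg]Br
Why: Grignard 1,2-addition to the chelated α-acyloxy ketone builds the quaternary carbinol as a racemate, and excess reagent removes the acetate by double addition; the aryl triisopropylsilyl ether should survive the magnesium alkoxides at or below 0 °C.

**Step 6**
Reactants: 11 racemic 2-Ar-but-3-ene-1,2-diol; 12 1,1′-carbonyldiimidazole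
Product: 14 racemic 4-Ar-4-vinyl-1,3-dioxolan-2-one, via imidazole-1-carboxylate 13 (not isolated)
Conditions: CDI (1.5 equiv), 4-(dimethylamino)pyridine (10 mol %), CH2Cl2, 25 → 40 °C
Reagents that add atoms: 1,1′-carbonyldiimidazole, O=C(n1ccnc1)n1ccnc1
Why: Carbonylation of a 1,2-diol: the primary hydroxyl is acylated first and the tertiary hydroxyl then closes the five-membered carbonate by 5-exo-trig attack with loss of imidazole.

**Step 7**
Reactants: 14 racemic 4-Ar-4-vinyl-1,3-dioxolan-2-one; 15 water
Product: 16 (2S)-2-Ar-but-3-ene-1,2-diol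
Conditions: Pd2(dba)3·CHCl3 (2.5 mol %), L (6 mol %), BEt3 (10 mol %), H2O (10 equiv), THF, 20 °C
Reagents that add atoms: water, O
Why: Zerovalent palladium ionises the allylic C–O bond of either enantiomer of 14 and CO2 is lost, giving an aryl-substituted π-allyl complex of divalent palladium with a pendant primary alkoxide in which the stereocentre is erased; its diastereomeric forms interconvert by π-σ-π shifts faster than they are trapped, so both enantiomers of 14 converge. The alkoxide binds BEt3, and the borate takes up water and passes hydroxide to the neighbouring aryl-bearing allyl terminus, forming the tertiary C–O bond. The closest known reaction type is the palladium/phosphoramidite/borane-catalysed decarboxylative allylic substitution of 4-aryl-4-vinyl-1,3-dioxolan-2-ones by water to give tertiary vinyl glycols. No ring closes; the dioxolanone ring is opened. The new stereocentre C-2 is set by the chiral phosphoramidite, which distinguishes the faces of the equilibrating allyl unit. The step needs branched rather than linear attack, which boron-templated delivery from the adjacent oxygen and the cation-stabilising aryl group should secure, and it needs the bulky ortho-silyloxy group to be tolerated, which is the untested point.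

**Step 8**
Reactants: 16 (2S)-2-Ar-but-3-ene-1,2-diol; 17 isobutyryl chloride
Product: 18 (2S)-2-hydroxy-2-Ar-but-3-en-1-yl 2-methylpropanoate
Conditions: isobutyryl chloride (1.05 equiv), pyridine (3 equiv), CH2Cl2, −20 → 0 °C
Reagents that add atoms: 2-methylpropanoyl chloride, CC(C)C(=O)Cl
Why: Chemoselective O-acylation: the primary hydroxyl reacts while the hindered tertiary benzylic hydroxyl does not, and the stereocentre is not touched.

**Step 9**
Reactants: 18 (2S)-2-hydroxy-2-Ar-but-3-en-1-yl 2-methylpropanoate; 19 ozone
Product: 22 (2R)-2,3-dihydroxy-2-Ar-propyl 2-methylpropanoate, via ozonide 20 (not isolated), via hydroxy aldehyde 21 (not isolated)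
Conditions: O3 (to the fading of Sudan Red 7B), CH2Cl2, −78 °C; PPh3 (1.2 equiv), −78 → 0 °C; then NaBH4 (2 equiv), MeOH, −40 °C; AcOH quench
Reagents that add atoms: ozone, [O-][O+]=O
Why: Criegee ozonolysis with reductive work-up: the monosubstituted alkene should react before the arene when ozone is metered by the indicator, the phosphine reduces the ozonide to the α-hydroxy aldehyde, and cold NaBH4 gives the primary alcohol (the formaldehyde co-product is reduced to methanol), the cold reduction and acid quench being chosen to stop isobutyryl migration between the two arms.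

**Step 10**
Reactants: 22 (2R)-2,3-dihydroxy-2-Ar-propyl 2-methylpropanoate; 23 methanesulfonyl chloride
Product: 24 (2S)-2-hydroxy-3-(methylsulfonyloxy)-2-Ar-propyl 2-methylpropanoate
Conditions: MsCl (1.2 equiv), Et3N (2 equiv), CH2Cl2, −30 °C
Reagents that add atoms: methanesulfonyl chloride, CS(=O)(=O)Cl
Why: Sulfonylation through the sulfene is fast at low temperature and selective for the only primary hydroxyl, the tertiary one being inert.

**Step 11**
Reactants: 24 (2S)-2-hydroxy-3-(methylsulfonyloxy)-2-Ar-propyl 2-methylpropanoate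
Product: 25 [(2R)-2-Ar-oxiran-2-yl]methyl 2-methylpropanoate
Conditions: 1,8-diazabicyclo[5.4.0]undec-7-ene (DBU, 1.5 equiv), CH2Cl2, 0 → 25 °C
Reagents that add atoms: none
Why: Intramolecular Williamson etherification (3-exo-tet) of the tertiary oxygen onto the primary mesylate closes the oxirane without breaking any bond at the stereocentre, so the configuration is kept and only the descriptor changes, while the non-nucleophilic amidine base spares the isobutyrate.

**Step 12**
Reactants: 25 [(2R)-2-Ar-oxiran-2-yl]methyl 2-methylpropanoate; 26 tigloyl chloride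
Product: 28 [(2R)-2-{5-methoxy-4-methyl-2-[(2E)-2-methylbut-2-enoyloxy]phenyl}oxiran-2-yl]methyl 2-methylpropanoate (the target), via phenol 27 (not isolated)
Conditions: Bu4NF (1.05 equiv), THF, −40 °C, 10 min; then pyridine (3 equiv), tigloyl chloride (2 equiv), −40 → 0 °C
Reagents that add atoms: (2E)-2-methylbut-2-enoyl chloride, C/C=C(\C)C(=O)Cl
Why: Fluoride cleavage of the aryl silyl ether gives the tetrabutylammonium phenoxide, which is O-acylated at once in the same flask so that it cannot attack the ester or the benzylic epoxide, and pyridine rather than a trialkylamine avoids deconjugation of the tigloyl group through a vinylketene.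

**Compound list** (Ar = 5-methoxy-4-methyl-2-(triisopropylsilyloxy)phenyl)
1 | 2,5-dimethoxytoluene | COc1ccc(OC)c(C)c1 | starting material
2 | chloroacetyl chloride | ClCC(=O)Cl | starting material
3 | 2-chloro-1-(2,5-dimethoxy-4-methylphenyl)ethan-1-one | ClCC(=O)c1cc(OC)c(C)cc1OC | intermediate
4 | potassium acetate | CC(=O)[O-].[K+] | starting material
5 | 2-(2,5-dimethoxy-4-methylphenyl)-2-oxoethyl acetate | CC(=O)OCC(=O)c1cc(OC)c(C)cc1OC | intermediate
6 | 2-(2-hydroxy-5-methoxy-4-methylphenyl)-2-oxoethyl acetate | CC(=O)OCC(=O)c1cc(OC)c(C)cc1O | intermediate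
7 | triisopropylsilyl trifluoromethanesulfonate | CC(C)[Si](C(C)C)(C(C)C)OS(=O)(=O)C(F)(F)F | starting material
8 | 2-Ar-2-oxoethyl acetate | CC(=O)OCC(=O)c1cc(OC)c(C)cc1O[Si](C(C)C)(C(C)C)C(C)C | intermediate
9 | vinylmagnesium bromide | C=C[Mg]Br | starting material
10 | racemic 2-hydroxy-2-Ar-but-3-en-1-yl acetate | CC(=O)OCC(O)(C=C)c1cc(OC)c(C)cc1O[Si](C(C)C)(C(C)C)C(C)C | intermediate (not isolated)
11 | racemic 2-Ar-but-3-ene-1,2-diol | OCC(O)(C=C)c1cc(OC)c(C)cc1O[Si](C(C)C)(C(C)C)C(C)C | intermediate
12 | 1,1′-carbonyldiimidazole | O=C(n1ccnc1)n1ccnc1 | starting material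
13 | racemic 2-hydroxy-2-Ar-but-3-en-1-yl 1H-imidazole-1-carboxylate | O=C(OCC(O)(C=C)c1cc(OC)c(C)cc1O[Si](C(C)C)(C(C)C)C(C)C)n2ccnc2 | intermediate (not isolated)
14 | racemic 4-Ar-4-vinyl-1,3-dioxolan-2-one | C=CC1(COC(=O)O1)c1cc(OC)c(C)cc1O[Si](C(C)C)(C(C)C)C(C)C | intermediate
15 | water | O | starting material
16 | (2S)-2-Ar-but-3-ene-1,2-diol | CC(C)[Si](C(C)C)(C(C)C)Oc1cc(C)c(OC)cc1[C@](O)(CO)C=C | intermediate
17 | isobutyryl chloride (2-methylpropanoyl chloride) | CC(C)C(=O)Cl | starting material
18 | (2S)-2-hydroxy-2-Ar-but-3-en-1-yl 2-methylpropanoate | CC(C)[Si](C(C)C)(C(C)C)Oc1cc(C)c(OC)cc1[C@](O)(COC(=O)C(C)C)C=C | intermediate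
19 | ozone | [O-][O+]=O | starting material
20 | (2S)-2-hydroxy-2-Ar-2-(1,2,4-trioxolan-3-yl)ethyl 2-methylpropanoate, both epimers at the trioxolane carbon | CC(C)[Si](C(C)C)(C(C)C)Oc1cc(C)c(OC)cc1[C@](O)(COC(=O)C(C)C)C2OCOO2 | intermediate (not isolated)
21 | (2S)-2-hydroxy-2-Ar-3-oxopropyl 2-methylpropanoate | CC(C)[Si](C(C)C)(C(C)C)Oc1cc(C)c(OC)cc1[C@](O)(COC(=O)C(C)C)C=O | intermediate (not isolated)
22 | (2R)-2,3-dihydroxy-2-Ar-propyl 2-methylpropanoate | CC(C)[Si](C(C)C)(C(C)C)Oc1cc(C)c(OC)cc1[C@](O)(COC(=O)C(C)C)CO | intermediate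
23 | methanesulfonyl chloride | CS(=O)(=O)Cl | starting material
24 | (2S)-2-hydroxy-3-(methylsulfonyloxy)-2-Ar-propyl 2-methylpropanoate | CC(C)[Si](C(C)C)(C(C)C)Oc1cc(C)c(OC)cc1[C@](O)(COC(=O)C(C)C)COS(C)(=O)=O | intermediate
25 | [(2R)-2-Ar-oxiran-2-yl]methyl 2-methylpropanoate | CC(C)[Si](C(C)C)(C(C)C)Oc1cc(C)c(OC)cc1[C@]1(COC(=O)C(C)C)CO1 | intermediate
26 | tigloyl chloride, (2E)-2-methylbut-2-enoyl chloride | C/C=C(\C)C(=O)Cl | starting material
27 | [(2R)-2-(2-hydroxy-5-methoxy-4-methylphenyl)oxiran-2-yl]methyl 2-methylpropanoate, formed as its tetrabutylammonium phenoxide | Oc1cc(C)c(OC)cc1[C@]1(COC(=O)C(C)C)CO1 | intermediate (not isolated)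
28 | [(2R)-2-{5-methoxy-4-methyl-2-[(2E)-2-methylbut-2-enoyloxy]phenyl}oxiran-2-yl]methyl 2-methylpropanoate | C/C=C(\C)C(=O)Oc1cc(C)c(OC)cc1[C@]1(COC(=O)C(C)C)CO1 | target

**Step count**
Total: 12 steps. Longest linear sequence: 12 steps, from 2,5-dimethoxytoluene 1.

**Steps most likely to fail**

Step 7. The bulky ortho-silyloxy group may slow ionisation, steer water to the unsubstituted allyl terminus, or weaken facial discrimination by the ligand. The fallback leaves allylpalladium chemistry and sets out from ketone 8. Wittig methylenation (Ph3P=CH2 from Ph3PCH3Br and KOtBu, THF, 0 °C) should give 2-Ar-prop-2-en-1-yl acetate F1, and iBu2AlH (CH2Cl2, −78 °C) should remove the acetate to give 2-Ar-prop-2-en-1-ol F2. Sharpless asymmetric epoxidation (Ti(OiPr)4 10 mol %, diethyl L-(+)-tartrate 12 mol %, tBuOOH, 4 Å molecular sieves, CH2Cl2, −20 °C) should then give the (S)-epoxy alcohol F3; the L-tartrate is the antipode expected to deliver oxygen to the required face of a 2-substituted allylic alcohol. Isobutyryl chloride and pyridine convert F3 into 25, where the route is rejoined.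

Step 9. During the basic reduction the isobutyryl group may migrate between the two primary oxygens by way of the tertiary one, which interchanges the two arms and lowers the enantiomeric purity; the electron-rich ring may also be attacked by ozone. The fallback reverses the roles of the arms so that no ester is present when an alkoxide is formed. It sets out from 14: step 7 run with the antipodal ligand should give (2R)-2-Ar-but-3-ene-1,2-diol F4. MsCl/Et3N (−30 °C) gives the primary mesylate F5, and DBU closes the (2R)-2-Ar-2-vinyloxirane F6. Ozone at −78 °C gives the ozonide F7, PPh3 gives the epoxy aldehyde F8, and NaBH4 at −78 °C gives the same epoxy alcohol F3 as above, which is acylated with isobutyryl chloride and pyridine to 25.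

Step 12. The liberated phenoxide may react within the molecule before it is acylated, by taking the isobutyryl group (which would be followed by epoxide migration) or by opening the benzylic epoxide through an ortho-quinone methide. The fallback separates the two events and avoids the phenoxide. It sets out from 25: Bu4NF buffered with AcOH (THF, 0 °C) should give the neutral phenol 27, which is isolated and esterified with tiglic acid, N,N′-dicyclohexylcarbodiimide and catalytic 4-(dimethylamino)pyridine (Steglich esterification) to reach 28. This fallback makes no compound outside the list (F0).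

**Further compounds**
F1 | step 7 | 2-Ar-prop-2-en-1-yl acetate | CC(=O)OCC(=C)c1cc(OC)c(C)cc1O[Si](C(C)C)(C(C)C)C(C)C
F2 | step 7 | 2-Ar-prop-2-en-1-ol | OCC(=C)c1cc(OC)c(C)cc1O[Si](C(C)C)(C(C)C)C(C)C
F3 | step 7 | [(2S)-2-Ar-oxiran-2-yl]methanol | CC(C)[Si](C(C)C)(C(C)C)Oc1cc(C)c(OC)cc1[C@]1(CO)CO1
F4 | step 9 | (2R)-2-Ar-but-3-ene-1,2-diol | CC(C)[Si](C(C)C)(C(C)C)Oc1cc(C)c(OC)cc1[C@@](O)(CO)C=C
F5 | step 9 | (2R)-2-hydroxy-2-Ar-but-3-en-1-yl methanesulfonate | CC(C)[Si](C(C)C)(C(C)C)Oc1cc(C)c(OC)cc1[C@@](O)(COS(C)(=O)=O)C=C
F6 | step 9 | (2R)-2-Ar-2-vinyloxirane | CC(C)[Si](C(C)C)(C(C)C)Oc1cc(C)c(OC)cc1[C@@]1(CO1)C=C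
F7 | step 9 | 3-[(2R)-2-Ar-oxiran-2-yl]-1,2,4-trioxolane, both epimers at the trioxolane carbon | CC(C)[Si](C(C)C)(C(C)C)Oc1cc(C)c(OC)cc1[C@@]2(CO2)C3OCOO3
F8 | step 9 | (2R)-2-Ar-oxirane-2-carbaldehyde | CC(C)[Si](C(C)C)(C(C)C)Oc1cc(C)c(OC)cc1[C@@]1(CO1)C=O
F0 | step 12 | none | none
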